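(The rate constants were chosen freely; what happens was integrated by code.)

A small charge of starting material, 0.10 M, has to become target over 10 µM of enzyme, and the second substrate, charged at 0.130 M, is its partner. The enzyme binds starting material, then second substrate, and the ternary complex releases target and enzyme. Meanwhile two second substrate can join without the enzyme to give self-condensation product.

    starting material + enzyme ⇌ starting complex (K1 = 21 M⁻¹, k1 = 33200 M⁻¹ s⁻¹)
    second substrate + starting complex ⇌ ternary complex (K2 = 44.1 M⁻¹, k2 = 91800 M⁻¹ s⁻¹)
    ternary complex → enzyme + target (k3 = 95.7 s⁻¹)
    2 second substrate → self-condensation product (k4 = 0.0778 M⁻¹ s⁻¹)

| flask | starting material | second substrate | enzyme | time | remark |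
|---|---|---|---|---|---|
| grey | 0.10 M | 0.130 M | 10 µM | 5.0 min | everything together at the start |
| green | 0.10 M (in portions, 2, over 1.0 min) | 0.130 M | 10 µM | 5.0 min | first portion at the start, last at 1.0 min |
| blue | 0.10 M (fed, over 1.0 min) | 0.130 M | 10 µM | 5.0 min | all else is in the flask from the start; the feed brings no volume worth counting |
| violet | 0.10 M | 0.130 M (fed, over 1.0 min) | 10 µM | 5.0 min | all else is in the flask from the start; the feed brings no volume worth counting |

1. the flask that comes out highest in amount of target, in percent of the starting material charged, or "all alike" when all lie within 1.5 percentage points (grey / green / blue / violet / all alike)
2. target at the end, in percent of the starting material charged, grey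
3. target at the end, in percent of the starting material charged, green
4. target at the end, in percent of the starting material charged, blue
5. target at the end, in percent of the starting material charged, violet

Each target takes one starting material and one second substrate, so second substrate has a margin of 0.0300 M. Each self-condensation burns two, so 0.0150 M of self-condensation product uses up that margin, and beyond it second substrate becomes the limiting reagent.

In the first instants of grey, binding is quick: starting material has a forward half-life of 2.1 s with the other concentrations held at their charge. Equilibrium constant times opening concentration is 2.1 for the first binding and 5.7 for the second, which, with both bindings taken at equilibrium, reckons 79.5% of the enzyme in ternary complex at the opening concentrations. The enzyme's top rate, V, is the last step's constant times the enzyme charge, 9.57 × 10⁻⁴ M s⁻¹. Self-condensation opens grey by taking second substrate at 0.00263 M s⁻¹, faster than V.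

The two rates meet at the break-even concentration Bb, where self-condensation spends second substrate as fast as the enzyme at top rate: 0.0784 M. At a concentration B, the enzyme's best share of the second substrate spent is one over one plus the square of B/Bb. In grey that share is 26.7% at the opening and 59.3% at half the charge. Taking the latter as the mean share gives an upper estimate of about 77.1% target. Late in the run second substrate thins, the enzyme leaves the ternary complex and target comes slowly. Green and blue hold their second substrate charge from the start, so this reckoning gives them no gain over grey.

Violet feeds second substrate at 0.00217 M s⁻¹, faster than V, so it builds up. With the enzyme at top rate and self-condensation left out, the reckoning puts it near 0.0726 M when the feed ends, under Bb. The share at half that level is 82.4%, which is worth 0.107 M of target, more than the starting material charged. This estimate therefore puts violet above grey.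

The forecast, lower for grey than this estimate, gave 70% for grey, 67% for green, 66.5% for blue and 82% for violet, so violet highest: "Feeding it keeps its concentration low and cuts that loss."

The flasks end at 67.3% in grey, 63.9% in green, 61.8% in blue and 78.0% in violet, so violet stands highest.

Over the first minute, mean second substrate in violet was 0.0458 M, below Bb, while in grey it was 0.0727 M, close to Bb. Raising the enzyme in violet to 2.5 × 10⁻⁵ M lifts Bb to 0.124 M, and that flask ends with 99.7% target and 0.0121 M self-condensation product.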